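## Retrosynthetic overview

1. The target comes from global deprotection of a fully protected ether. The key cut is the C4'–O–C8'' aryl alkyl ether, made late by a Mitsunobu coupling (inversion at C8'') between 7-O-benzyltricin **15** and the erythro C6–C3 alcohol **23**, two halves of about 30 heavy atoms each.
2. **15** comes from a flavanone, which comes from a chalcone, which comes from A-ring acetophenone **7** plus B-ring aldehyde **12** (Claisen–Schmidt). The pyranone C ring is the only ring built (oxa-Michael closure, then I2 dehydrogenation).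
3. **7** comes from resorcinol (ortho-lithiation/acetylation, then Ir C–H borylation/oxidation for the third oxygen). **12** comes from p-cresol (aerobic oxidation, dibromination, Cu-methoxylation).
4. **23** comes from 4-iodophenol plus methyl acrylate (Heck), then p-coumaryl alcohol, Sharpless epoxidation with D-(–)-DIPT, and benzylic epoxide opening with BnOH (inversion, sets 7''S). C8'' is inverted R→S in the Mitsunobu step.
5. Ring order: the three benzene rings are bought as arenes; a transient oxirane is formed in step 16 and opened in step 17; ring C is formed in steps 11–12.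

Assumption: (7''S,8''S) is taken exactly as encoded in the given SMILES (the threo isomer). The flavone 5-OH is left free after step 11 because its hydrogen bond to C4=O makes it unreactive under the later conditions.

This route is designed on paper from known reaction types; it has not been run.

## Route

### A-ring fragment

**Step 1**
Reactants: **1** resorcinol
Product: **2** 1,3-bis(methoxymethoxy)benzene
Conditions: MOMCl (2.5 eq), i-Pr2NEt, CH2Cl2, 0 °C → rt
Reagents that add atoms: chloromethyl methyl ether, COCCl
Why: Double O-alkylation (Williamson type) gives base-stable MOM ethers that are strong ortho-directing groups.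

**Step 2**
Reactants: **2**; **3** N-methoxy-N-methylacetamide
Product: **4** 1-[2,6-bis(methoxymethoxy)phenyl]ethan-1-one
Conditions: n-BuLi, THF, 0 °C, 1 h; then **3**, –78 °C → rt
Reagents that add atoms: none (acetyl comes from **3**)
Why: Directed ortho-metalation occurs only at C2, between the two chelating OMOM groups, and Weinreb acylation stops at the ketone.

**Step 3**
Reactants: **4**
Product: **5** 1-[2,6-bis(methoxymethoxy)-4-(pinacolboryl)phenyl]ethan-1-one
Conditions: [Ir(OMe)(cod)]2 (1.5 mol%), dtbpy (3 mol%), B2pin2 (0.6–1.0 eq), THF, 70 °C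
Reagents that add atoms: bis(pinacolato)diboron, CC1(C)OB(OC1(C)C)B1OC(C)(C)C(C)(C)O1
Why: Sterically controlled Ir-catalysed C–H borylation (Hartwig–Miyaura) goes to C4, the only C–H with no ortho substituent.

**Step 4**
Reactants: **5**
Product: **6** 1-[4-hydroxy-2,6-bis(methoxymethoxy)phenyl]ethan-1-one
Conditions: 30% H2O2, aq NaOH, THF, 0 °C; then adjust to pH 6
Reagents that add atoms: hydrogen peroxide, OO
Why: Oxidative boron-to-oxygen 1,2-migration turns C–B into C–OH at the same position; the di-ortho-substituted ketone is too hindered for Dakin or Baeyer–Villiger attack.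

**Step 5**
Reactants: **6**
Product: **7** 1-[4-(benzyloxy)-2,6-bis(methoxymethoxy)phenyl]ethan-1-one
Conditions: BnBr, K2CO3, DMF, rt
Reagents that add atoms: benzyl bromide, BrCc1ccccc1
Why: Williamson etherification of the only free phenol places the benzyl group on the future O7 with no regiochemical ambiguity.

### B-ring fragment

**Step 6**
Reactants: **8** p-cresol
Product: **9** 4-hydroxybenzaldehyde
Conditions: Co(OAc)2·4H2O (1 mol%), NaOH (3.5 eq), O2 (1 atm), MeOH, 60 °C
Reagents that add atoms: dioxygen, O=O
Why: Cobalt-catalysed aerobic benzylic oxidation of the p-cresolate (via the quinone methide) stops at the aldehyde.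

**Step 7**
Reactants: **9**
Product: **10** 3,5-dibromo-4-hydroxybenzaldehyde
Conditions: Br2 (2.1 eq), AcOH, rt
Reagents that add atoms: bromine, BrBr
Why: Electrophilic aromatic bromination occurs at both positions ortho to OH, with para blocked.

**Step 8**
Reactants: **10**
Product: **11** syringaldehyde (4-hydroxy-3,5-dimethoxybenzaldehyde)
Conditions: NaOMe (6 eq), CuCl (15 mol%), DMF/MeOH, 110 °C; then H3O+
Reagents that add atoms: sodium methoxide, [Na+].[O-]C
Why: Copper-catalysed Ullmann-type methoxylation replaces both aryl bromides.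

**Step 9**
Reactants: **11**
Product: **12** 3,5-dimethoxy-4-(methoxymethoxy)benzaldehyde
Conditions: MOMCl, i-Pr2NEt, CH2Cl2, 0 °C → rt
Reagents that add atoms: chloromethyl methyl ether, COCCl
Why: Acetal protection of the phenol keeps the aldehyde from being deactivated as a phenoxide in the basic aldol step.

### Flavone assembly

**Step 10**
Reactants: **7**; **12**
Product: **13** (E)-1-[4-(benzyloxy)-2,6-bis(methoxymethoxy)phenyl]-3-[3,5-dimethoxy-4-(methoxymethoxy)phenyl]prop-2-en-1-one
Conditions: 50% aq KOH, EtOH, rt, 24–48 h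
Reagents that add atoms: none
Why: Claisen–Schmidt aldol condensation with E1cB dehydration gives the E-chalcone.

**Step 11**
Reactants: **13**
Product: **14** (±)-7-(benzyloxy)-5-hydroxy-2-(4-hydroxy-3,5-dimethoxyphenyl)chroman-4-one
Conditions: 3 M HCl, MeOH/THF, 60 °C; then NaOAc, EtOH, reflux
Reagents that add atoms: none
Why: Acetal hydrolysis removes all three MOM groups and the 2'-OH closes ring C by 6-endo oxa-Michael addition; the racemic C2 centre is destroyed in the next step.

**Step 12**
Reactants: **14**
Product: **15** 7-(benzyloxy)-5-hydroxy-2-(4-hydroxy-3,5-dimethoxyphenyl)-4H-chromen-4-one (7-O-benzyltricin)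
Conditions: I2 (1.1 eq), pyridine, 95 °C
Reagents that add atoms: none
Why: Iodine-mediated dehydrogenation (α-iodination then HI elimination) converts flavanone to flavone and tolerates free phenols, as in the hesperidin-to-diosmin process.

### C6–C3 fragment

**Step 13**
Reactants: **16** 4-iodophenol; **17** methyl acrylate
Product: **18** methyl (E)-3-(4-hydroxyphenyl)prop-2-enoate
Conditions: Pd(OAc)2 (2 mol%), P(o-tol)3 (4 mol%), Et3N, DMF, 90 °C
Reagents that add atoms: none
Why: Mizoroki–Heck coupling; syn insertion and syn β-hydride elimination give the E-alkene.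

**Step 14**
Reactants: **18**
Product: **19** 4-[(E)-3-hydroxyprop-1-en-1-yl]phenol (p-coumaryl alcohol)
Conditions: DIBAL-H (3.5 eq), toluene, –78 → 0 °C; Rochelle salt work-up
Reagents that add atoms: none
Why: 1,2-Reduction of the enoate gives the allylic alcohol without touching the alkene.

**Step 15**
Reactants: **19**
Product: **20** 4-[(E)-3-hydroxyprop-1-en-1-yl]phenyl 2,2-dimethylpropanoate
Conditions: PivCl (1.05 eq), K2CO3, acetone, 0 °C
Reagents that add atoms: pivaloyl chloride, CC(C)(C)C(Cl)=O
Why: The phenoxide is acylated chemoselectively over the neutral alcohol, and the ester makes the ring electron-neutral so the later benzylic epoxide is stable and opens by an SN2-like path.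

**Step 16**
Reactants: **20**
Product: **21** 4-[(2R,3R)-3-(hydroxymethyl)oxiran-2-yl]phenyl 2,2-dimethylpropanoate
Conditions: Ti(Oi-Pr)4 (10 mol%), D-(–)-DIPT (14 mol%), t-BuOOH (2 eq), 4 Å MS, CH2Cl2, –20 °C
Reagents that add atoms: tert-butyl hydroperoxide, CC(C)(C)OO
Why: Sharpless asymmetric epoxidation; D-(–)-tartrate gives the (2R,3R)-trans-epoxide, the mirror image of the (2S,3S) product that L-(+)-tartrate gives with cinnamyl alcohol.

**Step 17**
Reactants: **21**
Product: **22** 4-[(1S,2R)-1-(benzyloxy)-2,3-dihydroxypropyl]phenyl 2,2-dimethylpropanoate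
Conditions: BnOH (10 eq), BF3·OEt2 (10 mol%), CH2Cl2, –30 → 0 °C; remove any threo epimer by chromatography
Reagents that add atoms: benzyl alcohol, OCc1ccccc1
Why: Lewis-acid-catalysed epoxide alcoholysis at the benzylic carbon with inversion (R→S) sets C7''; C8'' is untouched, giving the erythro (anti) diol.

**Step 18**
Reactants: **22**
Product: **23** 4-[(1S,2R)-1,3-bis(benzyloxy)-2-hydroxypropyl]phenyl 2,2-dimethylpropanoate
Conditions: Bu2SnO, toluene, reflux (–H2O); then BnBr, Bu4NI, 90 °C
Reagents that add atoms: benzyl bromide, BrCc1ccccc1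
Why: Stannylene-acetal activation benzylates the primary oxygen of the terminal 1,2-diol selectively, leaving only the C8'' hydroxyl free.

### Coupling and deprotection

**Step 19**
Reactants: **15**; **23**
Product: **24** 4-[(1S,2S)-1,3-bis(benzyloxy)-2-{4-[7-(benzyloxy)-5-hydroxy-4-oxo-4H-chromen-2-yl]-2,6-dimethoxyphenoxy}propyl]phenyl 2,2-dimethylpropanoate
Conditions: PPh3 (2 eq), DIAD (2 eq), THF, 0 → 40 °C
Reagents that add atoms: none
Why: Mitsunobu etherification; the acidic 4'-phenol displaces the activated C8'' oxygen by SN2 with inversion (R→S), giving the threo (7''S,8''S) ether, while the chelated 5-OH does not react.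

**Step 20**
Reactants: **24**
Product: **25** 4-[(1S,2S)-2-[4-(5,7-dihydroxy-4-oxo-4H-chromen-2-yl)-2,6-dimethoxyphenoxy]-1,3-dihydroxypropyl]phenyl 2,2-dimethylpropanoate
Conditions: H2 (1 atm), 10% Pd/C, EtOAc/MeOH, rt, monitored
Reagents that add atoms: none
Why: Catalytic hydrogenolysis cleaves the three unhindered PhCH2–O bonds; the hindered C7''–O bond on the ester-deactivated ring and the flavone C2=C3 react much more slowly.

**Step 21**
Reactants: **25**
Product: **26** (–)-(7''S,8''S)-4'',5,7-trihydroxy-3',5'-dimethoxy-4',8''-oxyflavonolignan-7'',9''-diol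
Conditions: K2CO3, degassed MeOH, 0 °C → rt; neutralise with AcOH
Reagents that add atoms: none
Why: Mild base methanolysis (transesterification) of the aryl pivalate releases the last phenol without acid, so the p-hydroxybenzylic C7'' centre cannot epimerise.

## Compound list

1 | resorcinol | Oc1cccc(O)c1 | starting material
2 | 1,3-bis(methoxymethoxy)benzene | COCOc1cccc(OCOC)c1 | intermediate
3 | N-methoxy-N-methylacetamide | CC(=O)N(C)OC | starting material
4 | 1-[2,6-bis(methoxymethoxy)phenyl]ethan-1-one | CC(=O)c1c(OCOC)cccc1OCOC | intermediate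
5 | 1-[2,6-bis(methoxymethoxy)-4-(4,4,5,5-tetramethyl-1,3,2-dioxaborolan-2-yl)phenyl]ethan-1-one | CC(=O)c1c(OCOC)cc(B2OC(C)(C)C(C)(C)O2)cc1OCOC | intermediate
6 | 1-[4-hydroxy-2,6-bis(methoxymethoxy)phenyl]ethan-1-one | CC(=O)c1c(OCOC)cc(O)cc1OCOC | intermediate
7 | 1-[4-(benzyloxy)-2,6-bis(methoxymethoxy)phenyl]ethan-1-one | CC(=O)c1c(OCOC)cc(OCc2ccccc2)cc1OCOC | intermediate
8 | p-cresol | Cc1ccc(O)cc1 | starting material
9 | 4-hydroxybenzaldehyde | O=Cc1ccc(O)cc1 | intermediate
10 | 3,5-dibromo-4-hydroxybenzaldehyde | O=Cc1cc(Br)c(O)c(Br)c1 | intermediate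
11 | syringaldehyde | COc1cc(C=O)cc(OC)c1O | intermediate
12 | 3,5-dimethoxy-4-(methoxymethoxy)benzaldehyde | COCOc1c(OC)cc(C=O)cc1OC | intermediate
13 | (E)-1-[4-(benzyloxy)-2,6-bis(methoxymethoxy)phenyl]-3-[3,5-dimethoxy-4-(methoxymethoxy)phenyl]prop-2-en-1-one | COCOc1cc(OCc2ccccc2)cc(OCOC)c1C(=O)/C=C/c1cc(OC)c(OCOC)c(OC)c1 | intermediate
14 | (±)-7-(benzyloxy)-5-hydroxy-2-(4-hydroxy-3,5-dimethoxyphenyl)chroman-4-one | COc1cc(C2CC(=O)c3c(O)cc(OCc4ccccc4)cc3O2)cc(OC)c1O | intermediate
15 | 7-(benzyloxy)-5-hydroxy-2-(4-hydroxy-3,5-dimethoxyphenyl)-4H-chromen-4-one | COc1cc(-c2cc(=O)c3c(O)cc(OCc4ccccc4)cc3o2)cc(OC)c1O | intermediate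
16 | 4-iodophenol | Oc1ccc(I)cc1 | starting material
17 | methyl acrylate | C=CC(=O)OC | starting material
18 | methyl (E)-3-(4-hydroxyphenyl)prop-2-enoate | COC(=O)/C=C/c1ccc(O)cc1 | intermediate
19 | 4-[(E)-3-hydroxyprop-1-en-1-yl]phenol | OC/C=C/c1ccc(O)cc1 | intermediate
20 | 4-[(E)-3-hydroxyprop-1-en-1-yl]phenyl 2,2-dimethylpropanoate | CC(C)(C)C(=O)Oc1ccc(/C=C/CO)cc1 | intermediate
21 | 4-[(2R,3R)-3-(hydroxymethyl)oxiran-2-yl]phenyl 2,2-dimethylpropanoate | OC[C@H]1O[C@@H]1c1ccc(OC(=O)C(C)(C)C)cc1 | intermediate
22 | 4-[(1S,2R)-1-(benzyloxy)-2,3-dihydroxypropyl]phenyl 2,2-dimethylpropanoate | OC[C@@H](O)[C@@H](OCc1ccccc1)c1ccc(OC(=O)C(C)(C)C)cc1 | intermediate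
23 | 4-[(1S,2R)-1,3-bis(benzyloxy)-2-hydroxypropyl]phenyl 2,2-dimethylpropanoate | O[C@H](COCc1ccccc1)[C@@H](OCc1ccccc1)c1ccc(OC(=O)C(C)(C)C)cc1 | intermediate
24 | 4-[(1S,2S)-1,3-bis(benzyloxy)-2-{4-[7-(benzyloxy)-5-hydroxy-4-oxo-4H-chromen-2-yl]-2,6-dimethoxyphenoxy}propyl]phenyl 2,2-dimethylpropanoate | COc1cc(-c2cc(=O)c3c(O)cc(OCc4ccccc4)cc3o2)cc(OC)c1O[C@@H](COCc1ccccc1)[C@@H](OCc1ccccc1)c1ccc(OC(=O)C(C)(C)C)cc1 | intermediate
25 | 4-[(1S,2S)-2-[4-(5,7-dihydroxy-4-oxo-4H-chromen-2-yl)-2,6-dimethoxyphenoxy]-1,3-dihydroxypropyl]phenyl 2,2-dimethylpropanoate | COc1cc(-c2cc(=O)c3c(O)cc(O)cc3o2)cc(OC)c1O[C@@H](CO)[C@@H](O)c1ccc(OC(=O)C(C)(C)C)cc1 | intermediate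
26 | (–)-(7''S,8''S)-4'',5,7-trihydroxy-3',5'-dimethoxy-4',8''-oxyflavonolignan-7'',9''-diol | COc1cc(-c2cc(=O)c3c(O)cc(O)cc3o2)cc(OC)c1O[C@@H](CO)[C@@H](O)c1ccc(O)cc1 | target

## Summary

Total steps: 21.

Longest linear sequence: 11 steps (1–5, 10–12, 19–21), about 52% of the total. The B-ring branch (steps 6–9) and the C6–C3 branch (steps 13–18) run in parallel.

Steps most likely to fail:

1. **Step 19 (Mitsunobu).** A di-ortho-substituted phenol must attack a flanked secondary alcohol, so slow conversion or elimination is possible. Fallback: make the ether on a primary carbon and set both stereocentres by C7''–C8'' bond formation instead.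
   - O-alkylate **15** (5-OH benzylated) with a bromoacetate and convert it to the N-(aryloxyacetyl)-(R)-4-benzyloxazolidin-2-one.
   - Run an Evans syn-aldol (Bu2BOTf, i-Pr2NEt) with 4-(benzyloxy)benzaldehyde (from **9** and BnBr), which gives the threo (7''S,8''S) adduct directly.
   - Remove the auxiliary reductively with NaBH4, then hydrogenolyse.

2. **Step 17 (benzylic epoxide opening).** Partial SN1 character would give the threo epimer, and Meinwald rearrangement is possible. Fallback: avoid substitution at the benzylic carbon altogether.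
   - Add vinylMgBr to 4-(benzyloxy)benzaldehyde to get the racemic 1-arylallyl alcohol.
   - Use Sharpless kinetic resolution, with the tartrate enantiomer that gives the (7''S)-erythro epoxy alcohol, so C7''–O is already in place.
   - O-benzylate, then open the terminal epoxide at C9'' with benzyl alkoxide to reach the 4''-OBn analogue of **23**.

3. **Step 20 (hydrogenolysis).** Competing cleavage of the benzylic C7''–O bond or saturation of the flavone C2=C3 is possible. Fallback: change the protecting-group logic so that O7'' and O9'' are released by fluoride.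
   - Open **21** with PhCO2H/Ti(Oi-Pr)4 and saponify to the erythro triol.
   - Re-protect the phenol and bridge O7''/O9'' as a di-tert-butylsilylene (t-Bu2Si(OTf)2), which leaves the C8'' hydroxyl free for the Mitsunobu step.
   - After coupling, only aryl benzyl ethers face Pd/H2, and HF·pyridine frees the diol.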